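Start from 38.7%, the mean E left at 60.0 min in the gamma, zeta and beta runs. Each of the three readings lies within 1.5 percentage points of it. Dusk and dawn are one charge, read at two times.

| setting | gamma | zeta | beta | dusk | dawn |
|---|---|---|---|---|---|
| E | 12 mM | 12 mM | 18 mM | 12 mM | 12 mM |
| G | 12 mM | 18 mM | 24 mM | 24.0 mM | 24.0 mM |
| remark | run made earlier | run made earlier | run made earlier |  |  |
| time |  |  |  | 80 min | 160 min |

- gamma (time / min: E / %, D / %, L / %): 8.00: 89, 11, 1; 25.0: 64, 33, 0; 40.0: 51, 49, 1; 60.0: 38, 61, 0
- zeta (time / min: E / %, D / %, L / %): 5.00: 92, 7, 0; 12.0: 79, 17, 1; 30.0: 60, 37, 1; 60.0: 40, 61, 0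
- beta (time / min: E / %, D / %, L / %): 5.00: 93, 7, 0; 12.0: 83, 16, 0; 30.0: 60, 39, 0; 60.0: 38, 60, 2

(standard deviation of a reading: 1.5 percentage points)

* which of these there is most of at the end, counted by the E in it, dusk (L / E / D)
* which of these there is most of at the end, counted by the E in it, dawn (L / E / D)
* amount of the one of these that there is most of at the end, in percent of the E charged, dusk
* amount of the one of these that there is most of at the end, in percent of the E charged, dawn

- L is meant together with its Z
- steps under discussion: E -> D; G -> X; D + X -> L; G + L <-> Z; G -> Q

The percentage of E left does not follow the charges, since the beta reading stands level with the gamma one, so treat the loss of E as first order and go to logarithms. Divide 60.0 min by the logarithm of the fall: 145 min is the decade time of E as these readings give it, the time in which [E] falls to a tenth.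

Dusk is then 0.550 of a decade and dawn 1.10, so my reckoning puts E at 28.2% in dusk and 7.94% in dawn. What has left E stands as D or L, which my reckoning puts together at 71.8% in dusk and 92.1% in dawn. L has read no higher than 2% in the earlier runs, so I commit to D in both, at somewhat less than those sums.

The forecast gives D at 71% in dusk and D at 79% in dawn: “D therefore stays the largest species”.

The flask gives D at 69.5% in dusk and D at 81.0% in dawn, so the forecast stands.

    E → D (k = 0.958 h⁻¹)
    G → X (k = 0.171 h⁻¹)
    D + X → L (k = 16.1 M⁻¹ h⁻¹)
    G + L ⇌ Z, settled at all times (K = 34.8 M⁻¹)
    G → Q (k = 0.157 h⁻¹)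

In dusk at 80.0 min, D is made 5.82 times faster than it is used up. Now take the decade time forward from the E of dusk, 27.9%: a further 80.0 min gives 7.85% for dawn, where the flask holds 7.77%.

Read dusk earlier, at 30 min. That is 0.207 of a decade, so the decade time puts E at 62.1% and leaves 37.9% for D and L, less than it gives E. The computed neighbour has E in the lead at 61.9%, with D at 37.9%.

The runs were generated by integration with made-up constants, and the scatter is random.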